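**Strategy.** Ring A of the flavone touches ring C only at C4a and C8a. A 4-pyranone that already holds the future C5 as an ester on its C3 and the future C8 as a methyl on its C2 therefore lacks just C6 and C7. A coumarin-8-ylacetyl chloride brings these two carbons, so the hindered flavone C6–coumarin C8 bond never has to be made by coupling. In one operation the pyranone dienolate is acylated (C7–C8) and the benzylic carbon closes onto the ester (C5–C6), giving the aromatic 5,7-dihydroxy ring. The precursors are a 6-anisyl-2-methyl-4-pyranone-3-carboxylate and the arylacetyl chloride made from commercial osthole, which already has the C8 side chain and the 7-O-methyl group.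

Key step: step 6

Remark: the target SMILES gives no descriptor for the tetra-ortho-substituted biaryl axis (flavone C6–coumarin C8), so the axis is made without control and the product is expected as the racemate if rotation is slow.

Step 1
Reactants: 1 osthole [7-methoxy-8-(3-methylbut-2-en-1-yl)-2H-chromen-2-one]
Product: 3 2-(7-methoxy-2-oxo-2H-chromen-8-yl)acetaldehyde, via glycol 2 (not isolated)
Conditions: OsO4 (cat.), NaIO4 (4 equiv), 2,6-lutidine (2 equiv), 1,4-dioxane/H2O 3:1, rt
Reagents that add atoms: osmium tetroxide OsO4, O=[Os](=O)(=O)=O (catalytic oxygen carrier); sodium periodate NaIO4, [Na+].[O-]I(=O)(=O)=O (terminal oxidant)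
Why: Lemieux–Johnson oxidation: OsO4 dihydroxylates the electron-rich trisubstituted prenyl alkene much faster than the electron-poor, lactone-conjugated C3=C4 bond of the coumarin, NaIO4 cleaves glycol 2 (its single stereocentre forms as a racemate and disappears in the cleavage) to the arylacetaldehyde and acetone, and 2,6-lutidine holds back over-oxidation.

Step 2
Reactants: 3 2-(7-methoxy-2-oxo-2H-chromen-8-yl)acetaldehyde
Product: 4 2-(7-methoxy-2-oxo-2H-chromen-8-yl)acetic acid
Conditions: NaClO2, NaH2PO4, 2-methyl-2-butene (excess), t-BuOH/H2O, 0 °C to rt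
Reagents that add atoms: sodium chlorite NaClO2, [Na+].[O-]Cl=O
Why: Pinnick oxidation: chlorous acid converts the aldehyde into the acid under buffered, mildly acidic conditions that leave the lactone, the C3=C4 alkene and the benzylic CH2 alone, while 2-methyl-2-butene takes up the hypochlorous acid that would otherwise chlorinate the electron-rich arene.

Step 3
Reactants: 4 2-(7-methoxy-2-oxo-2H-chromen-8-yl)acetic acid
Product: 5 2-(7-methoxy-2-oxo-2H-chromen-8-yl)acetyl chloride
Conditions: (COCl)2, DMF (cat.), CH2Cl2, 0 °C to rt; evaporate, use crude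
Reagents that add atoms: oxalyl chloride, O=C(Cl)C(=O)Cl
Why: Acyl chloride formation through the Vilsmeier-type chloroiminium species from DMF and oxalyl chloride; the conditions do not touch the lactone or the aryl methyl ether, and the volatile by-products leave on evaporation so that 5 can be used directly.

Step 4
Reactants: 6 3-(4-methoxyphenyl)prop-2-ynoic acid
Product: 7 3-(4-methoxyphenyl)prop-2-ynoyl chloride
Conditions: (COCl)2, DMF (cat.), CH2Cl2, 0 °C; evaporate cold, use crude
Reagents that add atoms: oxalyl chloride, O=C(Cl)C(=O)Cl
Why: The same DMF-catalysed acyl chloride formation; the low temperature and short contact time keep hydrogen chloride from adding across the conjugated triple bond.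

Step 5
Reactants: 7 3-(4-methoxyphenyl)prop-2-ynoyl chloride; 8 methyl acetoacetate
Product: 10 methyl 6-(4-methoxyphenyl)-2-methyl-4-oxo-4H-pyran-3-carboxylate, via acylated keto ester 9 (not isolated)
Conditions: MgCl2 (1 equiv), pyridine (2 equiv), CH2Cl2, 0 °C to rt; then DMAP (cat.), rt; 1 M HCl work-up
Reagents that add atoms: none
Why: Soft enolisation with MgCl2 and pyridine gives the chelated enolate of the β-keto ester, which is acylated on carbon by the alkynoyl chloride (C-acylation of a β-dicarbonyl), and the acetyl enol oxygen of 9 then adds to the ynone β-carbon in an amine-catalysed 6-endo-dig oxa-Michael closure that gives the conjugated 4-pyranone.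

Step 6
Reactants: 10 methyl 6-(4-methoxyphenyl)-2-methyl-4-oxo-4H-pyran-3-carboxylate; 5 2-(7-methoxy-2-oxo-2H-chromen-8-yl)acetyl chloride
Product: 12 5,7-dihydroxy-6-(7-methoxy-2-oxo-2H-chromen-8-yl)-2-(4-methoxyphenyl)-4H-chromen-4-one, via pyranonyl ketone 11 (not isolated)
Conditions: 10 (2.1 equiv), LiN(SiMe3)2 (2.1 equiv), THF, −78 °C; 5 (1.0 equiv) in THF added slowly, −78 °C; then LiN(SiMe3)2 (2.5 equiv), −78 to 0 °C; 1 M HCl, rt
Reagents that add atoms: none
Why: LiN(SiMe3)2 removes a proton from the C2 methyl group of 10, which is activated vinylogously by both the ring carbonyl and the C3 ester, and the terminal carbon of the dienolate attacks acyl chloride 5 (or the arylketene formed from it by loss of HCl) to make the future C7–C8 bond, the second equivalent of dienolate taking up the proton that ketone 11 releases. The second charge of base then makes the benzylic carbon of 11 (future C6) nucleophilic, and it adds to the neighbouring ester carbonyl in a 6-(enolendo)-exo-trig Dieckmann closure (C5–C6 bond), after which loss of methoxide and two enolisations give the aromatic 5,7-dihydroxy ring A. The closest known reaction type is acylation of a laterally deprotonated ortho-toluate followed by Dieckmann aromatisation to a 1,3-dihydroxyarene, combined with the established lateral deprotonation of 2-methyl-4-pyranones. No stereocentre is formed; the bond from the CH2 carbon to coumarin C8, carried through from 5, becomes the hindered biaryl axis, whose configuration is not controlled. The step needs attack at the acyl chloride and not at the coumarin lactone, and acylation on carbon and not on oxygen: the first is secured by the far higher electrophilicity of the acyl chloride or ketene at −78 °C and by the non-nucleophilic base, the second by the soft, delocalised dienolate with a lithium counter-ion in THF, and closure at the ester instead of the pyranone C4 carbonyl follows because only the ester can expel a leaving group and aromatise. The methoxide released is taken up at once by the acidic phenol of the product, and the acidic quench re-closes any lactone that has opened, since the Z geometry of the cinnamate is kept.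

Step 7
Reactants: 12 5,7-dihydroxy-6-(7-methoxy-2-oxo-2H-chromen-8-yl)-2-(4-methoxyphenyl)-4H-chromen-4-one
Product: 13 5,7-dihydroxy-6-(7-hydroxy-2-oxo-2H-chromen-8-yl)-2-(4-hydroxyphenyl)-4H-chromen-4-one (target)
Conditions: BBr3 (8 equiv), CH2Cl2, −78 °C to rt; H2O quench at 0 °C
Reagents that add atoms: none
Why: Lewis-acid ether cleavage: BBr3 coordinates each methoxy oxygen and bromide removes the methyl group by SN2 attack, with the free 5- and 7-hydroxyls held as borates until hydrolysis; the aprotic conditions at or below room temperature spare the lactone and avoid the hot protic acid that could open and re-close the pyranone (Wessely–Moser rearrangement) and so move the aryl group from C6 to C8.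

**Compound list**

1 | osthole, 7-methoxy-8-(3-methylbut-2-en-1-yl)-2H-chromen-2-one | COc1ccc2ccc(=O)oc2c1CC=C(C)C | starting material
2 | 8-(2,3-dihydroxy-3-methylbutyl)-7-methoxy-2H-chromen-2-one (racemic glycol) | COc1ccc2ccc(=O)oc2c1CC(O)C(C)(C)O | intermediate
3 | 2-(7-methoxy-2-oxo-2H-chromen-8-yl)acetaldehyde | COc1ccc2ccc(=O)oc2c1CC=O | intermediate
4 | 2-(7-methoxy-2-oxo-2H-chromen-8-yl)acetic acid | COc1ccc2ccc(=O)oc2c1CC(=O)O | intermediate
5 | 2-(7-methoxy-2-oxo-2H-chromen-8-yl)acetyl chloride | COc1ccc2ccc(=O)oc2c1CC(=O)Cl | intermediate
6 | 3-(4-methoxyphenyl)prop-2-ynoic acid | COc1ccc(C#CC(=O)O)cc1 | starting material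
7 | 3-(4-methoxyphenyl)prop-2-ynoyl chloride | COc1ccc(C#CC(=O)Cl)cc1 | intermediate
8 | methyl acetoacetate (methyl 3-oxobutanoate) | CC(=O)CC(=O)OC | starting material
9 | methyl 2-acetyl-5-(4-methoxyphenyl)-3-oxopent-4-ynoate (drawn as the keto form; enolised, so its central carbon is not a fixed stereocentre) | COC(=O)C(C(C)=O)C(=O)C#Cc1ccc(OC)cc1 | intermediate
10 | methyl 6-(4-methoxyphenyl)-2-methyl-4-oxo-4H-pyran-3-carboxylate | COC(=O)c1c(C)oc(-c2ccc(OC)cc2)cc1=O | intermediate
11 | methyl 6-(4-methoxyphenyl)-2-[3-(7-methoxy-2-oxo-2H-chromen-8-yl)-2-oxopropyl]-4-oxo-4H-pyran-3-carboxylate | COC(=O)c1c(CC(=O)Cc2c(OC)ccc3ccc(=O)oc23)oc(-c2ccc(OC)cc2)cc1=O | intermediate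
12 | 5,7-dihydroxy-6-(7-methoxy-2-oxo-2H-chromen-8-yl)-2-(4-methoxyphenyl)-4H-chromen-4-one | COc1ccc(-c2cc(=O)c3c(O)c(-c4c(OC)ccc5ccc(=O)oc45)c(O)cc3o2)cc1 | intermediate
13 | 5,7-dihydroxy-6-(7-hydroxy-2-oxo-2H-chromen-8-yl)-2-(4-hydroxyphenyl)-4H-chromen-4-one | O=c1ccc2ccc(O)c(-c3c(O)cc4oc(-c5ccc(O)cc5)cc(=O)c4c3O)c2o1 | target

**Step count and risks**

Total steps: 7. Longest linear sequence: 5 steps (steps 1, 2, 3, 6, 7); the pyranone arm (steps 4, 5) joins at step 6.

Step 6 is the most likely to fail. The dienolate may be acylated on oxygen, or the derived ketene may dimerise, so that no C–C bond forms. Ketone 11 may also close through its enol oxygen onto the ester to give an enol lactone, or base and dienolate may attack the coumarin lactone on warming. The fallback separates the two bond formations and replaces the acyl chloride by the aldehyde. It sets out from aldehyde 3 and pyranone 10. The dienolate of 10 (LiN(SiMe3)2, THF, −78 °C) adds to 3 in a vinylogous aldol reaction, quenched cold with acetic acid so that the alkoxide does not lactonise onto the ester. This should give the racemic alcohol methyl 2-[2-hydroxy-3-(7-methoxy-2-oxo-2H-chromen-8-yl)propyl]-6-(4-methoxyphenyl)-4-oxo-4H-pyran-3-carboxylate F1. Dess–Martin periodinane in CH2Cl2 oxidises F1 to ketone 11, now isolated, and NaH in THF (0 °C to rt) then effects the Dieckmann closure and aromatisation. The fallback rejoins the route at 12.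

Step 5 is second. Acylation may occur at the enolate oxygen, chloride or pyridine may add to the ynone, or the ring may close in the 5-exo mode to a furanone. The fallback builds the pyranone by an acylketene–enamine annulation, sets out from methyl acetoacetate 8 and rejoins at 10. Compound 8 is condensed with pyrrolidine (toluene, removal of water) to the enamine methyl (2E)-3-(pyrrolidin-1-yl)but-2-enoate F2. Separately, Meldrum's acid is acylated with 4-methoxybenzoyl chloride (pyridine, CH2Cl2, 0 °C to rt) to 5-[hydroxy(4-methoxyphenyl)methylidene]-2,2-dimethyl-1,3-dioxane-4,6-dione F3. Heating F3 with F2 in toluene at 110 °C releases acetone and CO2 to give 4-methoxybenzoylketene F4. The enamine carbon captures F4 and the ring closes to methyl 6-(4-methoxyphenyl)-2-methyl-4-oxo-2-(pyrrolidin-1-yl)-3,4-dihydro-2H-pyran-3-carboxylate F5, which loses pyrrolidine to give 10.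

Step 1 is third. The enolisable arylacetaldehyde may be degraded further through its enol, or the coumarin C3=C4 bond may be osmylated. The fallback avoids osmium, sets out from osthole 1 and rejoins at 3. mCPBA (CH2Cl2, 0 °C) epoxidises only the electron-rich trisubstituted alkene to the racemic epoxide 8-[(3,3-dimethyloxiran-2-yl)methyl]-7-methoxy-2H-chromen-2-one F6. H5IO6 in aqueous THF then opens F6 to glycol 2 and cleaves it in the same flask to aldehyde 3 and acetone.

**Further compounds**

F1 | step 6 | methyl 2-[2-hydroxy-3-(7-methoxy-2-oxo-2H-chromen-8-yl)propyl]-6-(4-methoxyphenyl)-4-oxo-4H-pyran-3-carboxylate (racemic) | COC(=O)c1c(CC(O)Cc2c(OC)ccc3ccc(=O)oc23)oc(-c2ccc(OC)cc2)cc1=O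
F2 | step 5 | methyl (2E)-3-(pyrrolidin-1-yl)but-2-enoate | COC(=O)/C=C(\C)N1CCCC1
F3 | step 5 | 5-[hydroxy(4-methoxyphenyl)methylidene]-2,2-dimethyl-1,3-dioxane-4,6-dione | COc1ccc(C(O)=C2C(=O)OC(C)(C)OC2=O)cc1
F4 | step 5 | 3-(4-methoxyphenyl)-3-oxoprop-1-en-1-one (4-methoxybenzoylketene) | COc1ccc(C(=O)C=C=O)cc1
F5 | step 5 | methyl 6-(4-methoxyphenyl)-2-methyl-4-oxo-2-(pyrrolidin-1-yl)-3,4-dihydro-2H-pyran-3-carboxylate (mixture of racemic diastereomers) | COC(=O)C1C(=O)C=C(c2ccc(OC)cc2)OC1(C)N3CCCC3
F6 | step 1 | 8-[(3,3-dimethyloxiran-2-yl)methyl]-7-methoxy-2H-chromen-2-one (racemic) | COc1ccc2ccc(=O)oc2c1CC1OC1(C)C
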